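**Retrosynthetic overview** (halimane numbering: ring A = C1–C5 + C10, ring B = C5–C10, side chain C11–C16 on C9; the target is read as 4S,5R,8R,9S,13E)
1. The C15 propanoate comes from the allylic alcohol; C12–C13 is cut as a Negishi sp3–sp2 coupling of a C12 alkylzinc with an (E)-alkenyl iodide (C13–C16).
2. Feature on which the route rests: ring A is a cyclohexene whose C1=C10 olefin lies between C2 and C5, with the quaternary C4 (CH3, CO2CH3) next to C5. C2–C3 and C4–C5 are therefore the two σ-bonds of a Diels–Alder between the ring-B 1-vinylcyclohexene C2=C1–C10=C5 and methyl methacrylate (C3=C4).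
3. The diene comes from an enol triflate and a vinylstannane (Stille); the ketone comes from asymmetric conjugate methylation–allylation of 2-methylcyclohex-2-enone, which sets C8 and C9; the allyl group is cut down to the C11–C12 silyloxyethyl arm.
4. Ring order: ring B is the starting enone, ring A is closed in the Diels–Alder, the side chain is finished last.

Key step: step 7

Assumption: the sense of induction in step 1 is set by the choice of ligand antipode; the antipode that gives the (3R) enolate is used.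

**Route**

Step 1
Reactants: 1 2-methylcyclohex-2-en-1-one; 2 allyl bromide
Product: 4 (2S,3R)-2-allyl-2,3-dimethylcyclohexan-1-one, via bromomagnesium enolate 3 (not isolated)
Conditions: MeMgBr (1.2 equiv), Cu(OTf)2 (3 mol %), chiral N-mesityl N'-(1-hydroxyalkyl)imidazolinium hexafluorophosphate (leucinol-derived NHC precursor, 4 mol %), Et2O, −30 °C; then 2 (3 equiv), DMPU, −30 °C → rt
Reagents that add atoms: methylmagnesium bromide, C[Mg]Br
Why: Copper-catalysed asymmetric conjugate addition sets the methyl-bearing carbon (C8) under ligand control, and the regiodefined magnesium enolate is then C-allylated anti to that pseudoaxial methyl (tandem conjugate addition–enolate alkylation), so the quaternary carbon (C9) should form with allyl trans to the C8 methyl and the two methyls cis.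

Step 2
Reactants: 4 (2S,3R)-2-allyl-2,3-dimethylcyclohexan-1-one
Product: 6 (2S,3R)-2,3-dimethyl-2-(2-oxoethyl)cyclohexan-1-one, via secondary ozonide 5 (not isolated)
Conditions: O3, CH2Cl2, −78 °C; then PPh3, −78 °C → rt
Reagents that add atoms: ozone, [O-][O+]=O
Why: Ozonolysis of the terminal olefin with reductive cleavage of the ozonide removes one carbon and leaves the aldehyde that becomes C12, without touching the ketone or the two stereocentres.

Step 3
Reactants: 6 (2S,3R)-2,3-dimethyl-2-(2-oxoethyl)cyclohexan-1-one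
Product: 7 (2S,3R)-2-(2-hydroxyethyl)-2,3-dimethylcyclohexan-1-one
Conditions: NaBH4 (0.3 equiv), EtOH/CH2Cl2, −78 °C
Reagents that add atoms: none
Why: Chemoselective borohydride reduction, since at −78 °C the unhindered aldehyde should be reduced far faster than the ketone flanked by the quaternary carbon.

Step 4
Reactants: 7 (2S,3R)-2-(2-hydroxyethyl)-2,3-dimethylcyclohexan-1-one
Product: 8 (2S,3R)-2-{2-[(tert-butyldimethylsilyl)oxy]ethyl}-2,3-dimethylcyclohexan-1-one
Conditions: TBSCl, imidazole, DMF, 0 °C → rt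
Reagents that add atoms: tert-butyldimethylsilyl chloride, CC(C)(C)[Si](C)(C)Cl
Why: Standard silylation of the primary alcohol, which also drains any cyclic hemiketal back to the open hydroxy ketone.

Step 5
Reactants: 8 (2S,3R)-2-{2-[(tert-butyldimethylsilyl)oxy]ethyl}-2,3-dimethylcyclohexan-1-one
Product: 10 (5R,6S)-6-{2-[(tert-butyldimethylsilyl)oxy]ethyl}-5,6-dimethylcyclohex-1-en-1-yl trifluoromethanesulfonate, via potassium enolate 9 (not isolated)
Conditions: KN(SiMe3)2 (KHMDS), THF, −78 °C; then PhNTf2, −78 → 0 °C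
Reagents that add atoms: N-phenylbis(trifluoromethanesulfonimide), O=S(=O)(N(c1ccccc1)S(=O)(=O)C(F)(F)F)C(F)(F)F
Why: Enolisation can only go toward the CH2 side because the other α-carbon is quaternary, and O-triflation of the enolate (enol triflate formation) fixes the future C5=C10 olefin.

Step 6
Reactants: 10 (5R,6S)-6-{2-[(tert-butyldimethylsilyl)oxy]ethyl}-5,6-dimethylcyclohex-1-en-1-yl trifluoromethanesulfonate; 11 tributyl(vinyl)stannane
Product: 12 tert-butyl{2-[(1S,6R)-2-ethenyl-1,6-dimethylcyclohex-2-en-1-yl]ethoxy}dimethylsilane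
Conditions: Pd(PPh3)4 (5 mol %), LiCl (3 equiv), THF, 65 °C
Reagents that add atoms: none
Why: Stille coupling of an enol triflate with a vinylstannane, in which LiCl converts the palladium triflate into the chloride for transmetalation and the C10–C1 bond forms with the ring olefin kept in place.

Step 7
Reactants: 12 tert-butyl{2-[(1S,6R)-2-ethenyl-1,6-dimethylcyclohex-2-en-1-yl]ethoxy}dimethylsilane; 13 methyl methacrylate
Product: 14 methyl (1S,5S,6R,8aR)-5-{2-[(tert-butyldimethylsilyl)oxy]ethyl}-1,5,6-trimethyl-1,2,3,5,6,7,8,8a-octahydronaphthalene-1-carboxylate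
Conditions: 13 (5 equiv), EtAlCl2 (0.5 equiv), CH2Cl2, −78 → −20 °C
Reagents that add atoms: none
Why: EtAlCl2 binds the ester carbonyl of 13 and lowers its LUMO, and the s-cis diene C2=C1–C10=C5 of 12 adds across C3=C4 in a concerted but asynchronous [4+2] in which the bond from the open terminus C2 to the β-carbon C3 runs ahead of the congested C4–C5 bond (ortho regiochemistry, the terminal ring residue on C5 directing more strongly than the internal one on C10). The closest known reaction type is the Lewis-acid-promoted Diels–Alder reaction of 1-vinylcyclohexenes with α-substituted acrylates. Ring A is closed by this intermolecular cycloaddition, both σ-bonds forming suprafacially on diene and dienophile, and its olefin can only arise at C1=C10 because C9 is quaternary. C5 is set by the π-face of the diene: with the C8 methyl equatorial the cis C9 methyl is pseudoaxial and screens one face of C10=C5, so the dienophile should add to the other face (that of H8 and C11), which places H5 cis to both ring-B methyls. C4 is set by the ester-endo transition state, which places CO2CH3 cis to C6 (the outside substituent of the diene terminus C5) and the C4 methyl cis to H5. The step therefore needs regio-, endo and facial selectivity; Lewis-acid activation sharpens the first two (no inside substituent at C2 or C5 opposes the exo methyl), whereas the facial bias rests on the pseudoaxial C9 methyl alone and is the weak point.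

Step 8
Reactants: 14 methyl (1S,5S,6R,8aR)-5-{2-[(tert-butyldimethylsilyl)oxy]ethyl}-1,5,6-trimethyl-1,2,3,5,6,7,8,8a-octahydronaphthalene-1-carboxylate
Product: 15 methyl (1S,5S,6R,8aR)-5-(2-hydroxyethyl)-1,5,6-trimethyl-1,2,3,5,6,7,8,8a-octahydronaphthalene-1-carboxylate
Conditions: TBAF, THF, 0 °C → rt
Reagents that add atoms: none
Why: Fluoride desilylation of the primary silyl ether, to which the hindered tertiary methyl ester and the trisubstituted olefin should be inert.

Step 9
Reactants: 15 methyl (1S,5S,6R,8aR)-5-(2-hydroxyethyl)-1,5,6-trimethyl-1,2,3,5,6,7,8,8a-octahydronaphthalene-1-carboxylate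
Product: 16 methyl (1S,5S,6R,8aR)-5-(2-iodoethyl)-1,5,6-trimethyl-1,2,3,5,6,7,8,8a-octahydronaphthalene-1-carboxylate
Conditions: I2, PPh3, imidazole, CH2Cl2, 0 °C → rt
Reagents that add atoms: iodine, [I][I]
Why: Appel-type iodination, in which iodide displaces the alkoxyphosphonium at the primary C12 by SN2 and no stereocentre is involved.

Step 10
Reactants: 17 but-2-yn-1-ol
Product: 18 tert-butyl(but-2-yn-1-yloxy)dimethylsilane
Conditions: TBSCl, imidazole, CH2Cl2, 0 °C → rt
Reagents that add atoms: tert-butyldimethylsilyl chloride, CC(C)(C)[Si](C)(C)Cl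
Why: Standard silylation of the primary propargylic alcohol.

Step 11
Reactants: 18 tert-butyl(but-2-yn-1-yloxy)dimethylsilane
Product: 20 tert-butyl{[(2E)-3-iodobut-2-en-1-yl]oxy}dimethylsilane, via alkenylzirconocene chloride 19 (not isolated)
Conditions: Cp2Zr(H)Cl (2 equiv), THF, 50 °C; then I2, THF, 0 °C
Reagents that add atoms: iodine, [I][I]
Why: Hydrozirconation is a syn addition and, with excess Cp2Zr(H)Cl at 50 °C, should equilibrate zirconium to the less hindered methyl-bearing alkyne carbon, so iodinolysis with retention gives the (E)-3-iodo isomer.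

Step 12
Reactants: 16 methyl (1S,5S,6R,8aR)-5-(2-iodoethyl)-1,5,6-trimethyl-1,2,3,5,6,7,8,8a-octahydronaphthalene-1-carboxylate; 20 tert-butyl{[(2E)-3-iodobut-2-en-1-yl]oxy}dimethylsilane
Product: 22 methyl (1S,5S,6R,8aR)-5-[(3E)-5-{[tert-butyl(dimethyl)silyl]oxy}-3-methylpent-3-en-1-yl]-1,5,6-trimethyl-1,2,3,5,6,7,8,8a-octahydronaphthalene-1-carboxylate, via alkylzinc iodide 21 (not isolated)
Conditions: Zn dust (BrCH2CH2Br/TMSCl activation), LiCl, THF, 40 °C; then 20, Pd(PPh3)4 (5 mol %), THF, 50 °C
Reagents that add atoms: none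
Why: Negishi coupling, in which zinc inserts into the primary C–I bond without touching the ester and the palladium-catalysed sp3–sp2 coupling with the alkenyl iodide forms C12–C13 with retention of the E geometry.

Step 13
Reactants: 22 methyl (1S,5S,6R,8aR)-5-[(3E)-5-{[tert-butyl(dimethyl)silyl]oxy}-3-methylpent-3-en-1-yl]-1,5,6-trimethyl-1,2,3,5,6,7,8,8a-octahydronaphthalene-1-carboxylate
Product: 23 methyl (1S,5S,6R,8aR)-5-[(3E)-5-hydroxy-3-methylpent-3-en-1-yl]-1,5,6-trimethyl-1,2,3,5,6,7,8,8a-octahydronaphthalene-1-carboxylate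
Conditions: TBAF, THF, 0 °C → rt
Reagents that add atoms: none
Why: Fluoride desilylation of the allylic silyl ether under conditions that leave the ester and both olefins alone.

Step 14
Reactants: 23 methyl (1S,5S,6R,8aR)-5-[(3E)-5-hydroxy-3-methylpent-3-en-1-yl]-1,5,6-trimethyl-1,2,3,5,6,7,8,8a-octahydronaphthalene-1-carboxylate
Product: 24 methyl (1S,5S,6R,8aR)-1,5,6-trimethyl-5-[(3E)-3-methyl-5-(propanoyloxy)pent-3-en-1-yl]-1,2,3,5,6,7,8,8a-octahydronaphthalene-1-carboxylate (CNP0279628.1)
Conditions: (EtCO)2O, Et3N, DMAP (cat.), CH2Cl2, 0 °C → rt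
Reagents that add atoms: propanoic anhydride, CCC(=O)OC(=O)CC
Why: DMAP-catalysed acylation of the primary allylic alcohol with the anhydride gives the propanoate without affecting any stereocentre or the olefin geometry.

**Compound list**
1 | 2-methylcyclohex-2-en-1-one | CC1=CCCCC1=O | starting material
2 | allyl bromide | C=CCBr | starting material
3 | bromomagnesium (3R)-2,3-dimethylcyclohex-1-en-1-olate | CC1=C(O[Mg]Br)CCC[C@H]1C | intermediate
4 | (2S,3R)-2-allyl-2,3-dimethylcyclohexan-1-one | C=CC[C@]1(C)C(=O)CCC[C@H]1C | intermediate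
5 | (2S,3R)-2,3-dimethyl-2-(1,2,4-trioxolan-3-ylmethyl)cyclohexan-1-one (secondary ozonide, epimers at the trioxolane carbon) | O1COOC1C[C@]2(C)C(=O)CCC[C@H]2C | intermediate
6 | (2S,3R)-2,3-dimethyl-2-(2-oxoethyl)cyclohexan-1-one | O=CC[C@]1(C)C(=O)CCC[C@H]1C | intermediate
7 | (2S,3R)-2-(2-hydroxyethyl)-2,3-dimethylcyclohexan-1-one | OCC[C@]1(C)C(=O)CCC[C@H]1C | intermediate
8 | (2S,3R)-2-{2-[(tert-butyldimethylsilyl)oxy]ethyl}-2,3-dimethylcyclohexan-1-one | CC(C)(C)[Si](C)(C)OCC[C@]1(C)C(=O)CCC[C@H]1C | intermediate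
9 | potassium (5R,6S)-6-{2-[(tert-butyldimethylsilyl)oxy]ethyl}-5,6-dimethylcyclohex-1-en-1-olate | CC(C)(C)[Si](C)(C)OCC[C@]1(C)C([O-])=CCC[C@H]1C.[K+] | intermediate
10 | (5R,6S)-6-{2-[(tert-butyldimethylsilyl)oxy]ethyl}-5,6-dimethylcyclohex-1-en-1-yl trifluoromethanesulfonate | CC(C)(C)[Si](C)(C)OCC[C@]1(C)C(OS(=O)(=O)C(F)(F)F)=CCC[C@H]1C | intermediate
11 | tributyl(vinyl)stannane | C=C[Sn](CCCC)(CCCC)CCCC | starting material
12 | tert-butyl{2-[(1S,6R)-2-ethenyl-1,6-dimethylcyclohex-2-en-1-yl]ethoxy}dimethylsilane | CC(C)(C)[Si](C)(C)OCC[C@]1(C)C(C=C)=CCC[C@H]1C | intermediate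
13 | methyl methacrylate | C=C(C)C(=O)OC | starting material
14 | methyl (1S,5S,6R,8aR)-5-{2-[(tert-butyldimethylsilyl)oxy]ethyl}-1,5,6-trimethyl-1,2,3,5,6,7,8,8a-octahydronaphthalene-1-carboxylate | CC(C)(C)[Si](C)(C)OCC[C@]1(C)C2=CCC[C@](C)(C(=O)OC)[C@@H]2CC[C@H]1C | intermediate
15 | methyl (1S,5S,6R,8aR)-5-(2-hydroxyethyl)-1,5,6-trimethyl-1,2,3,5,6,7,8,8a-octahydronaphthalene-1-carboxylate | OCC[C@]1(C)C2=CCC[C@](C)(C(=O)OC)[C@@H]2CC[C@H]1C | intermediate
16 | methyl (1S,5S,6R,8aR)-5-(2-iodoethyl)-1,5,6-trimethyl-1,2,3,5,6,7,8,8a-octahydronaphthalene-1-carboxylate | ICC[C@]1(C)C2=CCC[C@](C)(C(=O)OC)[C@@H]2CC[C@H]1C | intermediate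
17 | but-2-yn-1-ol | CC#CCO | starting material
18 | tert-butyl(but-2-yn-1-yloxy)dimethylsilane | CC#CCO[Si](C)(C)C(C)(C)C | intermediate
19 | chlorobis(cyclopentadienyl)[(2E)-4-{[tert-butyl(dimethyl)silyl]oxy}but-2-en-2-yl]zirconium (cyclopentadienyl rings drawn σ-bonded) | C/C(=C\CO[Si](C)(C)C(C)(C)C)[Zr](Cl)(C1C=CC=C1)C1C=CC=C1 | intermediate
20 | tert-butyl{[(2E)-3-iodobut-2-en-1-yl]oxy}dimethylsilane | I/C(C)=C/CO[Si](C)(C)C(C)(C)C | intermediate
21 | {2-[(1S,2R,5S,4aR)-5-(methoxycarbonyl)-1,2,5-trimethyl-1,2,3,4,4a,5,6,7-octahydronaphthalen-1-yl]ethyl}zinc iodide | I[Zn]CC[C@]1(C)C2=CCC[C@](C)(C(=O)OC)[C@@H]2CC[C@H]1C | intermediate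
22 | methyl (1S,5S,6R,8aR)-5-[(3E)-5-{[tert-butyl(dimethyl)silyl]oxy}-3-methylpent-3-en-1-yl]-1,5,6-trimethyl-1,2,3,5,6,7,8,8a-octahydronaphthalene-1-carboxylate | CC(C)(C)[Si](C)(C)OC/C=C(\C)CC[C@]1(C)C2=CCC[C@](C)(C(=O)OC)[C@@H]2CC[C@H]1C | intermediate
23 | methyl (1S,5S,6R,8aR)-5-[(3E)-5-hydroxy-3-methylpent-3-en-1-yl]-1,5,6-trimethyl-1,2,3,5,6,7,8,8a-octahydronaphthalene-1-carboxylate | OC/C=C(\C)CC[C@]1(C)C2=CCC[C@](C)(C(=O)OC)[C@@H]2CC[C@H]1C | intermediate
24 | methyl (1S,5S,6R,8aR)-1,5,6-trimethyl-5-[(3E)-3-methyl-5-(propanoyloxy)pent-3-en-1-yl]-1,2,3,5,6,7,8,8a-octahydronaphthalene-1-carboxylate | CCC(=O)OC/C=C(\C)CC[C@]1(C)C2=CCC[C@](C)(C(=O)OC)[C@@H]2CC[C@H]1C | target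

**Step count**
Total: 14 steps. Longest linear sequence: 12 steps (steps 1–9 and 12–14); steps 10–11 make the alkenyl iodide.

**Steps most likely to fail**

Step 7. What may go wrong: insufficient π-facial discrimination by the single pseudoaxial C9 methyl, erosion of endo selectivity through contact of the aluminium-bound ester with the C11 methylene, and a slow reaction at the congested C4–C5 bond that lets the regioisomer or diene decomposition compete. Fallback: it sets out from 12 and comes back at 14. The dienophile is changed to methacrolein and the promoter to a chiral cationic oxazaborolidine (made from diphenylprolinol and o-tolylboroxine, activated with Tf2NH; CH2Cl2, −78 °C), used as the antipode whose shielding of the enal matches the substrate bias. The smaller and more reactive formyl group should sit endo more easily and the catalyst decides which diene face is used, giving (1S,5S,6R,8aR)-5-{2-[(tert-butyldimethylsilyl)oxy]ethyl}-1,5,6-trimethyl-1,2,3,5,6,7,8,8a-octahydronaphthalene-1-carbaldehyde F1. Pinnick oxidation (NaClO2, NaH2PO4, 2-methylbut-2-ene, t-BuOH/H2O) should give the corresponding carboxylic acid F2, and methylation with TMSCHN2 (MeOH/toluene, 0 °C) returns 14.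

Step 1. What may go wrong: incomplete enantiofacial control in the methyl transfer, and sluggish or poorly diastereoselective C-allylation of the magnesium enolate. Fallback: it sets out from 1 and comes back at 4. Copper-catalysed asymmetric conjugate addition of Me3Al (copper thiophene-2-carboxylate CuO2CC4H3S, BINOL-derived bis(1-phenylethyl)amine phosphoramidite, Et2O, −30 °C) gives dimethylaluminium (3R)-2,3-dimethylcyclohex-1-en-1-olate F3. This is trapped with acetic anhydride as (3R)-2,3-dimethylcyclohex-1-en-1-yl acetate F4, which is isolated so that its enantiomeric purity can be checked before the quaternary centre is made. Cleavage with MeLi (2 equiv, THF, 0 °C) gives lithium (3R)-2,3-dimethylcyclohex-1-en-1-olate F5, which is allylated with 2 (THF/DMPU, −78 → 0 °C) to give 4.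

Step 12. What may go wrong: slow zinc insertion, protonolysis of the alkylzinc, or β-hydride elimination and homocoupling after transmetalation. Fallback: it sets out from 16 and comes back at 23, so that step 13 is not needed. Displacement of iodide with lithium acetylide–ethylenediamine complex (DMSO, rt) gives methyl (1S,5S,6R,8aR)-5-(but-3-yn-1-yl)-1,5,6-trimethyl-1,2,3,5,6,7,8,8a-octahydronaphthalene-1-carboxylate F6. Zirconium-catalysed methylalumination (Me3Al, Cp2ZrCl2, CH2Cl2, rt) adds CH3 and aluminium syn to give the (E)-alkenyldimethylalane F7. This is converted with n-BuLi (−78 °C) into the lithium butyl(dimethyl)alkenylalanate F8 and trapped with paraformaldehyde to give 23 directly; the hindered tertiary ester is expected to survive.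

**Further compounds**
F1 | step 7 | (1S,5S,6R,8aR)-5-{2-[(tert-butyldimethylsilyl)oxy]ethyl}-1,5,6-trimethyl-1,2,3,5,6,7,8,8a-octahydronaphthalene-1-carbaldehyde | CC(C)(C)[Si](C)(C)OCC[C@]1(C)C2=CCC[C@](C)(C=O)[C@@H]2CC[C@H]1C
F2 | step 7 | (1S,5S,6R,8aR)-5-{2-[(tert-butyldimethylsilyl)oxy]ethyl}-1,5,6-trimethyl-1,2,3,5,6,7,8,8a-octahydronaphthalene-1-carboxylic acid | CC(C)(C)[Si](C)(C)OCC[C@]1(C)C2=CCC[C@](C)(C(=O)O)[C@@H]2CC[C@H]1C
F3 | step 1 | dimethylaluminium (3R)-2,3-dimethylcyclohex-1-en-1-olate | CC1=C(O[Al](C)C)CCC[C@H]1C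
F4 | step 1 | (3R)-2,3-dimethylcyclohex-1-en-1-yl acetate | CC1=C(OC(C)=O)CCC[C@H]1C
F5 | step 1 | lithium (3R)-2,3-dimethylcyclohex-1-en-1-olate | CC1=C(O[Li])CCC[C@H]1C
F6 | step 12 | methyl (1S,5S,6R,8aR)-5-(but-3-yn-1-yl)-1,5,6-trimethyl-1,2,3,5,6,7,8,8a-octahydronaphthalene-1-carboxylate | C#CCC[C@]1(C)C2=CCC[C@](C)(C(=O)OC)[C@@H]2CC[C@H]1C
F7 | step 12 | (E)-alkenyldimethylalane from methylalumination of F6 | C[Al](C)/C=C(\C)CC[C@]1(C)C2=CCC[C@](C)(C(=O)OC)[C@@H]2CC[C@H]1C
F8 | step 12 | lithium butyl(dimethyl)alkenylalanate from F7 | [Li+].CCCC[Al-](C)(C)/C=C(\C)CC[C@]1(C)C2=CCC[C@](C)(C(=O)OC)[C@@H]2CC[C@H]1C
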